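The pitfall in a flask that changes temperature is to add up its minutes as if each were worth the same. I took the settings one at a time.

| flask | substrate | solid activator | temperature | remark | time |
|---|---|---|---|---|---|
| north-west | 0.54 M | 0.64 M | 80 °C | run made earlier |  |
| south | 1.2 M | 0.64 M | 102 °C | run made earlier |  |
| east | 0.80 M | 1.3 M | 80 °C | run made earlier |  |
| dawn | 0.80 M | 0.640 M |  | at 70 °C until 10 min, from then on at 110 °C | 20 min |
| noon | 0.80 M | 0.640 M | 70 °C |  | 20 min |
| spring | 0.80 M | 0.640 M | 90 °C |  | 20 min |
| midnight | 0.80 M | 0.640 M | 110 °C |  | 20 min |

| run | time / min | ring / % |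
|---|---|---|
| north-west | 2.00 | 3 |
| north-west | 4.00 | 0 |
| north-west | 6.00 | 4 |
| north-west | 8.00 | 5 |
| north-west | 10.0 | 6 |
| north-west | 12.0 | 9 |
| south | 0.250 | 1 |
| south | 0.833 | 1 |
| south | 1.50 | 3 |
| south | 2.00 | 5 |
| south | 3.00 | 7 |
| south | 4.00 | 11 |
| east | 2.50 | 3 |
| east | 5.00 | 3 |
| east | 8.00 | 4 |
| east | 10.0 | 5 |
| east | 12.0 | 12 |

(each reading ± 1.5 percentage points)

- at the start none of the solid activator is in solution

- the flask that comes out highest in amount of ring, in percent of the substrate charged, or "all alike" when all lie within 1.5 percentage points (dawn / noon / spring / midnight / all alike)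
- ring at the end, in percent of the substrate charged, dawn
- ring at the end, in percent of the substrate charged, noon
- ring at the end, in percent of the substrate charged, spring
- ring at the end, in percent of the substrate charged, midnight

Substrate and solid activator came first. By hand, a rate proportional to substrate leaves the percentage unchanged, and a rate proportional to activator raises it in step with the charge. The north-west run read 9 % at 12.0 min. The east run, with more of both, read 12 %, a gap of 3 percentage points under a scatter of 1.5 points per reading, so this reading rose by a smaller factor than the activator charge did. Dawn, noon, spring and midnight carry one charge anyway, so neither setting separates them.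

Temperature does. By hand, each degree multiplies the rate by the same factor. From the last reading of each run I took an average rate of 0.00750 min⁻¹ of the charge in the north-west run at 80 °C and 0.0275 min⁻¹ in the south run at 102 °C, a factor of 3.67. That factor carries the scatter of the readings, and the two runs differ in substrate as well as temperature, so it is an estimate that treats the percentage as independent of substrate. Spread evenly over the degrees, that gives 10.6 as my exchange rate, the number of minutes at 70 °C that do the turnover of one minute at 110 °C.

The last setting is the time of the change. Dawn's first 10 min count as 0.943 min at 110 °C, so dawn holds 10.9 min of hot minutes, about half of midnight's 20 min. At the extrapolated 0.0441 min⁻¹, I reckoned dawn at 48.3 %, noon at 8.32 % and spring at 27.1 %. Midnight's straight line reached 88.2 %; I expected it to bend down as substrate fell, but I kept midnight highest.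

The forecast also named midnight, with dawn 37 %, noon 8 %, spring 28 % and midnight 58 %, holding that “All runs start slowly because the solid must first dissolve”. It put dawn lower than I did.

The flasks gave dawn 60.7 %, noon 4.58 %, spring 37.3 % and midnight 65.5 %, so midnight stood highest.

    solid activator ⇌ activator, rate k1*(cs1 - [activator]) while solid is left; crystals form when [activator] > cs1 (solubility = 0.410 M, k = 0.658 min⁻¹)
    substrate + activator → activated form (k = 1.52 L mol⁻¹ min⁻¹, Ea = 91.0 kJ mol⁻¹)
    activated form → ring (k = 0.790 min⁻¹, Ea = 102 kJ mol⁻¹)
    activator ⇌ dormant form (K = 0.570, k = 0.777 min⁻¹, Ea = 108 kJ mol⁻¹, ΔH = −8.00 kJ mol⁻¹)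
    substrate + activated form → open dimer (k = 0.378 L mol⁻¹ min⁻¹, Ea = 65.0 kJ mol⁻¹)
    (constants at 110 °C)

Dawn's 10.9 min of hot minutes stand beside midnight at 10.0 min, where ring was 58.3 %, and dawn's 60.7 % lies above my 48.3 %. Noon left for 200 min counts 18.8 min of hot minutes, close to midnight's 20 min, yet noon then holds 38.8 % ring against midnight's 65.5 % and 44.4 % open dimer against midnight's 22.1 %, and the activation energy of the open-dimer path lies below that of the ring path by 37.0 kJ mol⁻¹.

(The earlier runs and the new flask come from a simulation from invented constants; noise was put on by code.)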